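**Plan**
1. Retrosynthesis: cut C14=C15 (Horner–Wadsworth–Emmons), then C2–C3 (ketene acetal onto the ring peroxycarbenium ion), then both ring C–O bonds (H2O2 supplies O–O), then C4–C5, traced to a temporary β-lactone made from a methyl carbinol; the chain is cut at C10–C11 (cross-metathesis) and C5–CH3 (Grignard) back to (R)-citronellal.
2. Enabling feature: ring atoms O1–C5–C4–C3 form a β-oxygenated ketone pattern and C5 is an O-bearing quaternary carbon flanked by CH3, C4H2 and C6H2. Its precursor is a methyl carbinol whose C5–H lies 1,4 to a carbenoid carbon on an acetoacetate tether, so C4–C5 can be closed as a ring bond of an oxetan-2-one; the O–C(=O) tether later leaves as CO2.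
3. Forward: chain assembly from (R)-citronellal, diazoacetoacetate, oxetan-2-one (temporary ring, closed at C4–C5), then perhydrolysis/decarboxylation/peroxyhemiketalisation builds the 1,2-dioxolane, then the C3 acetate arm, the phenyldiene and the free acid.
4. Stereochemistry: C7 from (R)-citronellal; C5 from the lipase-resolved (S)-carbinol, carried with retention (C–H insertion) then inversion (perhydrolysis) to 5R; C3 by addition to the dioxolanyl cation, where little facial bias is expected and the C3 epimer is separated; both alkenes E from the stabilised phosphonate.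

Key step: step 8

Remark: locants C1–C17 in the text follow the target acid chain (C1 = carboxyl carbon; C3, C4, C5 = ring carbons; C7 = side-chain methine; C14–C17 = diene); compound names use their own locants.

Step 1
Reactants: 1 (R)-citronellal
Product: 2 (4R)-4,8-dimethylnon-7-en-2-ol (C2 epimers)
Conditions: MeMgBr, THF, −78 to 0 °C; aq NH4Cl
Reagents that add atoms: methylmagnesium bromide, C[Mg]Br
Why: Grignard addition to the aldehyde installs the C5 methyl group; the carbinol centre forms without control (resolved in step 2) and C7 comes unchanged from the chiral pool.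

Step 2
Reactants: 2 (4R)-4,8-dimethylnon-7-en-2-ol (C2 epimers)
Product: 3 (2S,4R)-4,8-dimethylnon-7-en-2-ol
Conditions: immobilised Candida antarctica lipase B, vinyl acetate, hexane, 30 °C; chromatography
Reagents that add atoms: none
Why: Enzymatic kinetic resolution by transesterification should acylate the (2R) epimer of the methyl carbinol (the usual preference of this lipase), leaving the (2S,4R) alcohol, whose C–H centre is the one later converted into C5.

Step 3
Reactants: 4 pent-4-en-1-ol
Product: 5 triisopropyl(pent-4-en-1-yloxy)silane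
Conditions: TIPSCl, imidazole, DMF, 25 °C
Reagents that add atoms: chlorotriisopropylsilane, CC(C)[Si](Cl)(C(C)C)C(C)C
Why: Standard silylation gives an acid-robust primary silyl ether that should survive the Lewis-acid steps 9 and 10.

Step 4
Reactants: 3 (2S,4R)-4,8-dimethylnon-7-en-2-ol; 5 triisopropyl(pent-4-en-1-yloxy)silane
Product: 6 (2S,4R,7E)-4-methyl-11-(triisopropylsilyloxy)undec-7-en-2-ol (some 7Z expected)
Conditions: second-generation Grubbs catalyst RuCl2(=CHPh)(PCy3)(H2IMes) (5 mol %), excess 5, CH2Cl2, 40 °C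
Reagents that add atoms: none
Why: Olefin cross-metathesis of the prenyl-type trisubstituted alkene with the terminal alkene (isobutene lost) appends C11–C14 with the protected oxygen; alkene geometry is irrelevant because the bond is hydrogenated next.

Step 5
Reactants: 6 (2S,4R,7E)-4-methyl-11-(triisopropylsilyloxy)undec-7-en-2-ol
Product: 7 (2S,4R)-4-methyl-11-(triisopropylsilyloxy)undecan-2-ol
Conditions: H2 (1 atm), 10% Pd/C, EtOAc, 25 °C
Reagents that add atoms: none
Why: Heterogeneous hydrogenation saturates the chain so that no alkene can compete for the carbenoid in step 8.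

Step 6
Reactants: 7 (2S,4R)-4-methyl-11-(triisopropylsilyloxy)undecan-2-ol; 8 2,2,6-trimethyl-4H-1,3-dioxin-4-one
Product: 9 (2S,4R)-4-methyl-11-(triisopropylsilyloxy)undecan-2-yl 3-oxobutanoate
Conditions: xylene, 135 °C, acetone distilled off
Reagents that add atoms: none
Why: Thermal cycloreversion of the dioxinone releases acetylketene, which acylates the secondary alcohol at oxygen without touching the carbinol stereocentre (acetoacetylation).

Step 7
Reactants: 9 (2S,4R)-4-methyl-11-(triisopropylsilyloxy)undecan-2-yl 3-oxobutanoate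
Product: 10 (2S,4R)-4-methyl-11-(triisopropylsilyloxy)undecan-2-yl 2-diazo-3-oxobutanoate
Conditions: 4-acetamidobenzenesulfonyl azide, Et3N, MeCN, 0 to 25 °C
Reagents that add atoms: 4-acetamidobenzenesulfonyl azide, CC(=O)Nc1ccc(cc1)S(=O)(=O)N=[N+]=[N-]
Why: Regitz diazo transfer to the activated methylene of the β-keto ester places the carbenoid precursor on the carbon that becomes C4.

Step 8
Reactants: 10 (2S,4R)-4-methyl-11-(triisopropylsilyloxy)undecan-2-yl 2-diazo-3-oxobutanoate
Product: 11 (4S)-3-acetyl-4-methyl-4-[(2R)-2-methyl-9-(triisopropylsilyloxy)nonyl]oxetan-2-one (C3 epimers)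
Conditions: Rh2(OAc)4 (1 mol %), CH2Cl2, 40 °C, slow addition of 10
Reagents that add atoms: none
Why: Rh2(OAc)4 expels N2 from 10 to give an electrophilic acceptor/acceptor rhodium carbenoid on the future C4, which inserts through a concerted three-centre transition state into the carbinol C–H bond of its own ester alkoxy group, so that the new C4–C5 bond is the ring-closing bond. The closest known reaction type is the Rh2(OAc)4-catalysed formation of β-lactones from diazomalonate and α-diazo-β-keto esters of secondary alcohols. The ring closed is an oxetan-2-one, formed by 1,4-C–H insertion (carbenoid carbon to the O-bearing methine carbon). The quaternary C5 is set with retention from the (S)-carbinol centre, because the carbon enters on the face of the C–H bond it replaces; the α-carbon is also stereogenic but is of no consequence since it becomes the C4 methylene. The step needs 1,4-insertion to win over 1,5-insertion into the C6 methylene or the C5 methyl group and over carbene dimerisation: the methine is the most hydridic C–H (tertiary and α to oxygen), the β C–H bonds are deactivated inductively by the acyloxy group, the chain carries no alkene, and slow addition keeps the diazo concentration low.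

Step 9
Reactants: 11 (4S)-3-acetyl-4-methyl-4-[(2R)-2-methyl-9-(triisopropylsilyloxy)nonyl]oxetan-2-one
Product: 14 (5R)-3-methoxy-3,5-dimethyl-5-[(2R)-2-methyl-9-(triisopropylsilyloxy)nonyl]-1,2-dioxolane (C3 epimers), via hydroperoxy keto acid 12 (not isolated), via dioxolanol 13 (not isolated)
Conditions: anhydrous H2O2 in Et2O (excess), TMSOTf, Et2O, −78 to 0 °C; then 25 °C; then MeOH, PPTS, 25 °C
Reagents that add atoms: hydrogen peroxide, OO; methanol, CO
Why: Proposed new method: Lewis-acid activation of the lactone carbonyl should let H2O2 open the strained oxetan-2-one by alkyl–oxygen cleavage at the tertiary C5 from the face opposite the departing carboxylate (borderline SN2; full ionisation is disfavoured by the two carbonyl groups on the adjacent carbon and the leaving group stays tethered on its own face), giving the C5 hydroperoxide with inversion; the resulting β-keto acid then loses CO2 (which removes the tether), the hydroperoxide closes onto the methyl ketone (5-exo peroxyhemiketal, forming the 1,2-dioxolane) and MeOH/PPTS exchanges OH for OMe; the closest known reaction types are the Lewis-acid perhydrolysis of 2,2-disubstituted oxetanes with inversion at the tertiary carbon and the acid-mediated alkyl–oxygen opening of β,β-disubstituted β-lactones.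

Step 10
Reactants: 14 (5R)-3-methoxy-3,5-dimethyl-5-[(2R)-2-methyl-9-(triisopropylsilyloxy)nonyl]-1,2-dioxolane; 15 tert-butyl[(1-methoxyethenyl)oxy]dimethylsilane
Product: 16 methyl 2-[(3R,5R)-3,5-dimethyl-5-[(2R)-2-methyl-9-(triisopropylsilyloxy)nonyl]-1,2-dioxolan-3-yl]acetate
Conditions: TiCl4, CH2Cl2, −78 °C; chromatographic separation from the C3 epimer
Reagents that add atoms: none
Why: TiCl4 ionises the cyclic peroxyketal to the 1,2-dioxolan-3-ylium (peroxycarbenium) ion, which the silyl ketene acetal captures in a Mukaiyama-type addition; C3 is set here under weak substrate control (CH3 versus CH2R at C5), so both C3 epimers are expected in comparable amounts and the (3R,5R) isomer is isolated by chromatography.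

Step 11
Reactants: 16 methyl 2-[(3R,5R)-3,5-dimethyl-5-[(2R)-2-methyl-9-(triisopropylsilyloxy)nonyl]-1,2-dioxolan-3-yl]acetate
Product: 17 methyl 2-[(3R,5R)-5-[(2R)-9-hydroxy-2-methylnonyl]-3,5-dimethyl-1,2-dioxolan-3-yl]acetate
Conditions: HF·pyridine, pyridine, THF, 0 to 25 °C
Reagents that add atoms: none
Why: Fluoride cleavage of the primary silyl ether under buffered, non-basic conditions should spare the dialkyl peroxide and the base-sensitive β-peroxy ester.

Step 12
Reactants: 17 methyl 2-[(3R,5R)-5-[(2R)-9-hydroxy-2-methylnonyl]-3,5-dimethyl-1,2-dioxolan-3-yl]acetate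
Product: 18 methyl 2-[(3R,5R)-3,5-dimethyl-5-[(2R)-2-methyl-9-oxononyl]-1,2-dioxolan-3-yl]acetate
Conditions: Dess–Martin periodinane, NaHCO3, CH2Cl2, 0 to 25 °C
Reagents that add atoms: none
Why: Dess–Martin oxidation of the primary alcohol is neutral and non-reducing, conditions that a fully substituted dialkyl peroxide should tolerate.

Step 13
Reactants: 18 methyl 2-[(3R,5R)-3,5-dimethyl-5-[(2R)-2-methyl-9-oxononyl]-1,2-dioxolan-3-yl]acetate; 19 diethyl [(2E)-3-phenylprop-2-en-1-yl]phosphonate
Product: 20 methyl 2-[(3R,5R)-3,5-dimethyl-5-[(2R,9E,11E)-2-methyl-12-phenyldodeca-9,11-dien-1-yl]-1,2-dioxolan-3-yl]acetate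
Conditions: 19, LiN(SiMe3)2, THF, −78 °C; then 18, −78 to 0 °C
Reagents that add atoms: none
Why: Horner–Wadsworth–Emmons olefination with the preformed lithiated cinnamylphosphonate should give the new C14=C15 bond E (stabilised allylic phosphonate anion) while the styryl bond stays E, and no free amide base is left to enolise the ester.

Step 14
Reactants: 20 methyl 2-[(3R,5R)-3,5-dimethyl-5-[(2R,9E,11E)-2-methyl-12-phenyldodeca-9,11-dien-1-yl]-1,2-dioxolan-3-yl]acetate
Product: 21 2-[(3R,5R)-3,5-dimethyl-5-[(2R,9E,11E)-2-methyl-12-phenyldodeca-9,11-dien-1-yl]-1,2-dioxolan-3-yl]acetic acid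
Conditions: LiOH, THF/H2O, 0 to 25 °C; then 1 M HCl to pH 3 at 0 °C
Reagents that add atoms: lithium hydroxide, [Li+].[OH-]
Why: Saponification by acyl–oxygen cleavage should leave the ring intact, since the peroxide carbons carry no hydrogen for base-induced fragmentation and no stereocentre is touched.

**Compound list**
1 | (R)-citronellal, (3R)-3,7-dimethyloct-6-enal | C[C@H](CCC=C(C)C)CC=O | starting material
2 | (4R)-4,8-dimethylnon-7-en-2-ol (C2 epimers) | C[C@H](CCC=C(C)C)CC(C)O | intermediate
3 | (2S,4R)-4,8-dimethylnon-7-en-2-ol | C[C@H](CCC=C(C)C)C[C@H](C)O | intermediate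
4 | pent-4-en-1-ol | C=CCCCO | starting material
5 | triisopropyl(pent-4-en-1-yloxy)silane | C=CCCCO[Si](C(C)C)(C(C)C)C(C)C | intermediate
6 | (2S,4R,7E)-4-methyl-11-(triisopropylsilyloxy)undec-7-en-2-ol | C[C@H](CC/C=C/CCCO[Si](C(C)C)(C(C)C)C(C)C)C[C@H](C)O | intermediate
7 | (2S,4R)-4-methyl-11-(triisopropylsilyloxy)undecan-2-ol | C[C@H](CCCCCCCO[Si](C(C)C)(C(C)C)C(C)C)C[C@H](C)O | intermediate
8 | 2,2,6-trimethyl-4H-1,3-dioxin-4-one | CC1=CC(=O)OC(C)(C)O1 | starting material
9 | (2S,4R)-4-methyl-11-(triisopropylsilyloxy)undecan-2-yl 3-oxobutanoate | CC(=O)CC(=O)O[C@@H](C)C[C@H](C)CCCCCCCO[Si](C(C)C)(C(C)C)C(C)C | intermediate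
10 | (2S,4R)-4-methyl-11-(triisopropylsilyloxy)undecan-2-yl 2-diazo-3-oxobutanoate | CC(=O)C(=[N+]=[N-])C(=O)O[C@@H](C)C[C@H](C)CCCCCCCO[Si](C(C)C)(C(C)C)C(C)C | intermediate
11 | (4S)-3-acetyl-4-methyl-4-[(2R)-2-methyl-9-(triisopropylsilyloxy)nonyl]oxetan-2-one (C3 epimers) | CC(=O)C1C(=O)O[C@@]1(C)C[C@H](C)CCCCCCCO[Si](C(C)C)(C(C)C)C(C)C | intermediate
12 | (3R,5R)-2-acetyl-3-hydroperoxy-3,5-dimethyl-12-(triisopropylsilyloxy)dodecanoic acid (C2 epimers) | CC(=O)C(C(=O)O)[C@](C)(OO)C[C@H](C)CCCCCCCO[Si](C(C)C)(C(C)C)C(C)C | intermediate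
13 | (5R)-3,5-dimethyl-5-[(2R)-2-methyl-9-(triisopropylsilyloxy)nonyl]-1,2-dioxolan-3-ol (C3 epimers) | C[C@H](CCCCCCCO[Si](C(C)C)(C(C)C)C(C)C)C[C@]1(C)CC(C)(O)OO1 | intermediate
14 | (5R)-3-methoxy-3,5-dimethyl-5-[(2R)-2-methyl-9-(triisopropylsilyloxy)nonyl]-1,2-dioxolane (C3 epimers) | C[C@H](CCCCCCCO[Si](C(C)C)(C(C)C)C(C)C)C[C@]1(C)CC(C)(OC)OO1 | intermediate
15 | tert-butyl[(1-methoxyethenyl)oxy]dimethylsilane | C=C(OC)O[Si](C)(C)C(C)(C)C | starting material
16 | methyl 2-[(3R,5R)-3,5-dimethyl-5-[(2R)-2-methyl-9-(triisopropylsilyloxy)nonyl]-1,2-dioxolan-3-yl]acetate | C[C@H](CCCCCCCO[Si](C(C)C)(C(C)C)C(C)C)C[C@]1(C)C[C@](C)(CC(=O)OC)OO1 | intermediate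
17 | methyl 2-[(3R,5R)-5-[(2R)-9-hydroxy-2-methylnonyl]-3,5-dimethyl-1,2-dioxolan-3-yl]acetate | C[C@H](CCCCCCCO)C[C@]1(C)C[C@](C)(CC(=O)OC)OO1 | intermediate
18 | methyl 2-[(3R,5R)-3,5-dimethyl-5-[(2R)-2-methyl-9-oxononyl]-1,2-dioxolan-3-yl]acetate | C[C@H](CCCCCCC=O)C[C@]1(C)C[C@](C)(CC(=O)OC)OO1 | intermediate
19 | diethyl [(2E)-3-phenylprop-2-en-1-yl]phosphonate | CCOP(=O)(C/C=C/c1ccccc1)OCC | starting material
20 | methyl 2-[(3R,5R)-3,5-dimethyl-5-[(2R,9E,11E)-2-methyl-12-phenyldodeca-9,11-dien-1-yl]-1,2-dioxolan-3-yl]acetate | C[C@H](CCCCCC/C=C/C=C/c1ccccc1)C[C@]1(C)C[C@](C)(CC(=O)OC)OO1 | intermediate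
21 | 2-[(3R,5R)-3,5-dimethyl-5-[(2R,9E,11E)-2-methyl-12-phenyldodeca-9,11-dien-1-yl]-1,2-dioxolan-3-yl]acetic acid | C[C@H](CCCCCC/C=C/C=C/c1ccccc1)C[C@]1(C)C[C@](C)(CC(=O)O)OO1 | target

Total step count: 14. Longest linear sequence: 13 steps (1 to 21 through steps 1, 2 and 4–14).

**Steps most likely to fail**

Step 9 (proposed new method). The opening may go through full ionisation at C5 with loss of configuration, or the β-lactone may fragment by decarboxylative elimination to the enone before H2O2 captures it. The fallback uses known chemistry, sets out from 11 and comes back at 14. Lactone 11 is saponified with LiOH at 0 °C and acidified, the β-keto acid losing CO2 to give (4S,6R)-4-hydroxy-4,6-dimethyl-13-(triisopropylsilyloxy)tridecan-2-one F1. NaBH4 reduces this to (4S,6R)-4,6-dimethyl-13-(triisopropylsilyloxy)tridecane-2,4-diol F2. Selective mesylation of the secondary hydroxyl (MsCl, Et3N) gives (4S,6R)-4-hydroxy-4,6-dimethyl-13-(triisopropylsilyloxy)tridecan-2-yl methanesulfonate F3, which KOtBu closes, with retention at the tertiary carbon, to (2S)-2,4-dimethyl-2-[(2R)-2-methyl-9-(triisopropylsilyloxy)nonyl]oxetane F4. Ethereal H2O2/TMSOTf then opens the oxetane at the tertiary carbon with inversion (the established oxetane perhydrolysis) to (4R,6R)-4-hydroperoxy-4,6-dimethyl-13-(triisopropylsilyloxy)tridecan-2-ol F5. 2-Methoxypropene/PPTS masks the hydroperoxide as (4R,6R)-4-[(2-methoxypropan-2-yl)peroxy]-4,6-dimethyl-13-(triisopropylsilyloxy)tridecan-2-ol F6, Dess–Martin oxidation gives (4R,6R)-4-[(2-methoxypropan-2-yl)peroxy]-4,6-dimethyl-13-(triisopropylsilyloxy)tridecan-2-one F7, and MeOH/PPTS removes the peroxyketal with cyclisation and ketalisation to 14.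

Step 8 (key step). Insertion may occur 1,5 into the C6 methylene to give a γ-lactone, or the carbenoid may dimerise, instead of closing the four-membered ring. The fallback forms C4–C5 by olefination and sets C5 by reagent control; it sets out from 7 and comes back at 14. Dess–Martin oxidation of 7 gives (4R)-4-methyl-11-(triisopropylsilyloxy)undecan-2-one F8. Horner–Wadsworth–Emmons reaction with triethyl phosphonoacetate gives ethyl (2E,5R)-3,5-dimethyl-12-(triisopropylsilyloxy)dodec-2-enoate F9, and iBu2AlH reduces it to (2E,5R)-3,5-dimethyl-12-(triisopropylsilyloxy)dodec-2-en-1-ol F10. Sharpless epoxidation (Ti(OiPr)4, L-(+)-diethyl tartrate, tBuOOH) sets the quaternary carbon in [(2S,3S)-3-methyl-3-[(2R)-2-methyl-9-(triisopropylsilyloxy)nonyl]oxiran-2-yl]methanol F11. Oxidation gives (2R,3S)-3-methyl-3-[(2R)-2-methyl-9-(triisopropylsilyloxy)nonyl]oxirane-2-carbaldehyde F12, and MeMgBr gives 1-[(2S,3S)-3-methyl-3-[(2R)-2-methyl-9-(triisopropylsilyloxy)nonyl]oxiran-2-yl]ethan-1-ol F13. NaAlH2(OCH2CH2OMe)2 opens the epoxide at the secondary carbon to the same (4S,6R)-4,6-dimethyl-13-(triisopropylsilyloxy)tridecane-2,4-diol F2, which continues through the oxetane sequence described above to 14.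

Step 10. Poor facial selectivity at C3 is expected, because the cation sees only CH3 versus CH2R at C5, and this would erode throughput. The fallback replaces the irreversible C–C addition by a reversible C–O ring closure; it sets out from 13 (isolated by omitting the methanol treatment of step 9) and comes back at 16. 2-Methoxypropene/PPTS traps the open-chain tautomer of 13 as (4R,6R)-4-[(2-methoxypropan-2-yl)peroxy]-4,6-dimethyl-13-(triisopropylsilyloxy)tridecan-2-one F7. Horner–Wadsworth–Emmons olefination with trimethyl phosphonoacetate gives methyl (2E,5R,7R)-5-[(2-methoxypropan-2-yl)peroxy]-3,5,7-trimethyl-14-(triisopropylsilyloxy)tetradec-2-enoate F14, and PPTS/MeOH frees methyl (2E,5R,7R)-5-hydroperoxy-3,5,7-trimethyl-14-(triisopropylsilyloxy)tetradec-2-enoate F15. Et2NH then closes this by intramolecular 5-exo oxa-Michael addition to 16; a chair-like transition state with the ester arm and the larger C5 substituent both pseudo-equatorial should favour the cis arrangement, and because the closure is reversible under base the unwanted C3 epimer can be re-equilibrated and recycled.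

Further compounds
F1 | step 9 | (4S,6R)-4-hydroxy-4,6-dimethyl-13-(triisopropylsilyloxy)tridecan-2-one | CC(=O)C[C@@](C)(O)C[C@H](C)CCCCCCCO[Si](C(C)C)(C(C)C)C(C)C
F2 | step 9 | (4S,6R)-4,6-dimethyl-13-(triisopropylsilyloxy)tridecane-2,4-diol (C2 epimers) | CC(O)C[C@@](C)(O)C[C@H](C)CCCCCCCO[Si](C(C)C)(C(C)C)C(C)C
F3 | step 9 | (4S,6R)-4-hydroxy-4,6-dimethyl-13-(triisopropylsilyloxy)tridecan-2-yl methanesulfonate (C2 epimers) | CC(OS(C)(=O)=O)C[C@@](C)(O)C[C@H](C)CCCCCCCO[Si](C(C)C)(C(C)C)C(C)C
F4 | step 9 | (2S)-2,4-dimethyl-2-[(2R)-2-methyl-9-(triisopropylsilyloxy)nonyl]oxetane (C4 epimers) | CC1C[C@@](C)(O1)C[C@H](C)CCCCCCCO[Si](C(C)C)(C(C)C)C(C)C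
F5 | step 9 | (4R,6R)-4-hydroperoxy-4,6-dimethyl-13-(triisopropylsilyloxy)tridecan-2-ol (C2 epimers) | CC(O)C[C@](C)(OO)C[C@H](C)CCCCCCCO[Si](C(C)C)(C(C)C)C(C)C
F6 | step 9 | (4R,6R)-4-[(2-methoxypropan-2-yl)peroxy]-4,6-dimethyl-13-(triisopropylsilyloxy)tridecan-2-ol (C2 epimers) | CC(O)C[C@](C)(OOC(C)(C)OC)C[C@H](C)CCCCCCCO[Si](C(C)C)(C(C)C)C(C)C
F7 | step 9 | (4R,6R)-4-[(2-methoxypropan-2-yl)peroxy]-4,6-dimethyl-13-(triisopropylsilyloxy)tridecan-2-one | CC(=O)C[C@](C)(OOC(C)(C)OC)C[C@H](C)CCCCCCCO[Si](C(C)C)(C(C)C)C(C)C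
F8 | step 8 | (4R)-4-methyl-11-(triisopropylsilyloxy)undecan-2-one | CC(=O)C[C@H](C)CCCCCCCO[Si](C(C)C)(C(C)C)C(C)C
F9 | step 8 | ethyl (2E,5R)-3,5-dimethyl-12-(triisopropylsilyloxy)dodec-2-enoate | CCOC(=O)/C=C(\C)C[C@H](C)CCCCCCCO[Si](C(C)C)(C(C)C)C(C)C
F10 | step 8 | (2E,5R)-3,5-dimethyl-12-(triisopropylsilyloxy)dodec-2-en-1-ol | OC/C=C(\C)C[C@H](C)CCCCCCCO[Si](C(C)C)(C(C)C)C(C)C
F11 | step 8 | [(2S,3S)-3-methyl-3-[(2R)-2-methyl-9-(triisopropylsilyloxy)nonyl]oxiran-2-yl]methanol | OC[C@@H]1O[C@@]1(C)C[C@H](C)CCCCCCCO[Si](C(C)C)(C(C)C)C(C)C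
F12 | step 8 | (2R,3S)-3-methyl-3-[(2R)-2-methyl-9-(triisopropylsilyloxy)nonyl]oxirane-2-carbaldehyde | O=C[C@@H]1O[C@@]1(C)C[C@H](C)CCCCCCCO[Si](C(C)C)(C(C)C)C(C)C
F13 | step 8 | 1-[(2S,3S)-3-methyl-3-[(2R)-2-methyl-9-(triisopropylsilyloxy)nonyl]oxiran-2-yl]ethan-1-ol (carbinol epimers) | CC(O)[C@@H]1O[C@@]1(C)C[C@H](C)CCCCCCCO[Si](C(C)C)(C(C)C)C(C)C
F14 | step 10 | methyl (2E,5R,7R)-5-[(2-methoxypropan-2-yl)peroxy]-3,5,7-trimethyl-14-(triisopropylsilyloxy)tetradec-2-enoate | COC(=O)/C=C(\C)C[C@](C)(OOC(C)(C)OC)C[C@H](C)CCCCCCCO[Si](C(C)C)(C(C)C)C(C)C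
F15 | step 10 | methyl (2E,5R,7R)-5-hydroperoxy-3,5,7-trimethyl-14-(triisopropylsilyloxy)tetradec-2-enoate | COC(=O)/C=C(\C)C[C@](C)(OO)C[C@H](C)CCCCCCCO[Si](C(C)C)(C(C)C)C(C)C
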